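## Retrosynthetic overview

Locants follow the dictyol skeleton: five-membered ring C1–C5 (C3=C4, methyl C17 on C4); seven-membered ring C1, C5–C10 (OH on C6, side chain on C7, C10=C18); oxolane O–C11–C12–C13–C14; C15 = CMe2OAc.

1. Endgame: target ⇐ C6 desilylation, C15 acetylation ⇐ C17 deoxygenation (CH2OH → CH3) ⇐ C10 methylenation ⇐ C1 decarboxylation of a bicyclic keto enal ester.
2. Key disconnection: C1–C5 and C3=C4 together, by an amine-catalysed Michael/aldol condensation of an open-chain keto ester dialdehyde that already carries the oxolane.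
3. Enabling feature: the C3=C4 alkene carries a one-carbon group on C4 (C17, read as CHO), and ring-fusion C1 is α to C10 (exocyclic methylene read as ketone). C5 is therefore the β-carbon of an enal, C1 a β-keto ester carbon and C3 an aldehyde 1,4 to C10. Because C1 and C5 are already linked through C10–C9–C8–C7–C6, one event closes both carbocycles.
4. Ring order: oxolane first (step 3); seven-membered ring (C1–C5) and five-membered ring (C3=C4) in the same operation (step 15).
5. Chain: nerol → Sharpless epoxidation (C7, C11) → allyl cuprate opening → Shi epoxidation/5-exo closure (C14) → Felkin–Anh alkynylation (C6) → Roskamp β-keto ester → C1 alkylation.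

Key step: step 15

Assumption: the C15 tertiary alcohol is carried unprotected, and the cis-fused ring junction (H-1 cis to H-5) is taken to be the more stable C1 epimer of the cyclopentene-fused cycloheptanone, so C1 is set by equilibration.

## Route

Step 1
Reactants: 1 nerol
Product: 2 (2S,3R)-2,3-epoxynerol
Conditions: Ti(OiPr)4 (10 mol%), L-(+)-diethyl tartrate (12 mol%), t-BuOOH, 4 Å MS, CH2Cl2, −20 °C
Reagents that add atoms: tert-butyl hydroperoxide CC(C)(C)OO
Why: Sharpless asymmetric epoxidation of the (Z)-allylic alcohol with the L-(+)-tartrate should give the (2S,3R)-epoxide, which fixes C11 directly and C7 after inversion.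

Step 2
Reactants: 2 (2S,3R)-2,3-epoxynerol; 3 allylmagnesium bromide
Product: 4 (2R,3R)-3,7-dimethyl-2-(prop-2-en-1-yl)oct-6-ene-1,3-diol
Conditions: 3 (3 equiv), CuI (10 mol%), THF/Et2O, −40 → 0 °C; aq. NH4Cl
Reagents that add atoms: none
Why: Copper-catalysed SN2 opening of the 2,3-epoxy alcohol should occur at the secondary carbon (the fully substituted carbon is blocked) with inversion, which sets C7 and frees the C11 tertiary alcohol.

Step 3
Reactants: 4 (2R,3R)-3,7-dimethyl-2-(prop-2-en-1-yl)oct-6-ene-1,3-diol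
Product: 6 2-[(2R,5R)-5-[(2R)-1-hydroxypent-4-en-2-yl]-5-methyloxolan-2-yl]propan-2-ol, via epoxy diol 5 (not isolated)
Conditions: L-fructose-derived Shi ketone (30 mol%), Oxone (2KHSO5·KHSO4·K2SO4), K2CO3, Bu4NHSO4, MeCN/CH2(OMe)2/aq. Na2B4O7 buffer, 0 °C; then CSA (10 mol%), CH2Cl2, 0 °C
Reagents that add atoms: potassium peroxymonosulfate [K+].[O-]S(=O)(=O)OO
Why: Shi epoxidation should attack only the trisubstituted alkene and give the (S)-epoxide under catalyst control, and acid-catalysed 5-exo opening by the tertiary hydroxyl with inversion should then set C14 and give the 2,5-trans oxolane (a minor 6-endo oxane is expected and removed).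

Step 4
Reactants: 6 2-[(2R,5R)-5-[(2R)-1-hydroxypent-4-en-2-yl]-5-methyloxolan-2-yl]propan-2-ol
Product: 7 (2S)-2-[(2R,5R)-5-(2-hydroxypropan-2-yl)-2-methyloxolan-2-yl]pent-4-enal
Conditions: TEMPO (10 mol%), PhI(OAc)2, CH2Cl2, 23 °C
Reagents that add atoms: none
Why: Oxoammonium (TEMPO) oxidation is selective for the primary alcohol and mild enough to keep the α-stereocentre.

Step 5
Reactants: 7 (2S)-2-[(2R,5R)-5-(2-hydroxypropan-2-yl)-2-methyloxolan-2-yl]pent-4-enal; 8 tert-butyldimethyl(prop-2-yn-1-yloxy)silane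
Product: 10 (4R,5R)-1-[(tert-butyldimethylsilyl)oxy]-5-[(2R,5R)-5-(2-hydroxypropan-2-yl)-2-methyloxolan-2-yl]oct-7-en-2-yn-4-ol, via lithium acetylide 9 (not isolated)
Conditions: 8 (2.5 equiv), n-BuLi (2.4 equiv), THF, −78 °C; then 7, −78 °C
Reagents that add atoms: none
Why: 1,2-Addition of the lithium acetylide in THF (non-chelating) should follow the Felkin–Anh model with the quaternary oxolane carbon as the large group, which gives the C6 configuration of the target.

Step 6
Reactants: 10 (4R,5R)-propargylic alcohol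
Product: 11 (2E,4S,5R)-1-[(tert-butyldimethylsilyl)oxy]-5-[(2R,5R)-5-(2-hydroxypropan-2-yl)-2-methyloxolan-2-yl]octa-2,7-dien-4-ol
Conditions: NaAlH2(OCH2CH2OMe)2 (Red-Al), THF, 0 → 23 °C; aq. Rochelle salt
Reagents that add atoms: none
Why: Hydroxyl-directed trans-hydroalumination of the propargylic alcohol should give only the (E)-allylic alcohol.

Step 7
Reactants: 11 (2E,4S,5R)-allylic alcohol
Product: 12 2-[(2R,5R)-5-[(4R,5S,6E)-5,8-bis[(tert-butyldimethylsilyl)oxy]octa-1,6-dien-4-yl]-5-methyloxolan-2-yl]propan-2-ol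
Conditions: TBSCl, imidazole, DMAP (10 mol%), DMF, 40 °C
Reagents that add atoms: tert-butyldimethylsilyl chloride CC(C)(C)[Si](C)(C)Cl
Why: Silylation with the silyl chloride should take the secondary C6 hydroxyl and leave the tertiary C15 hydroxyl free for the late acetylation.

Step 8
Reactants: 12 bis-silyl ether
Product: 14 (4R,5S,6E)-5,8-bis[(tert-butyldimethylsilyl)oxy]-4-[(2R,5R)-5-(2-hydroxypropan-2-yl)-2-methyloxolan-2-yl]oct-6-en-1-ol, via B-alkyl-9-BBN 13 (not isolated)
Conditions: 9-BBN (2.5 equiv), THF, 0 → 23 °C; then aq. NaOH, H2O2, 0 °C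
Reagents that add atoms: hydrogen peroxide OO
Why: Hydroboration–oxidation with 9-BBN should be selective for the terminal alkene over the 1,2-disubstituted alkene flanked by two allylic oxygens, and gives the anti-Markovnikov alcohol (C10).

Step 9
Reactants: 14 primary alcohol
Product: 15 (4R,5S,6E)-5,8-bis[(tert-butyldimethylsilyl)oxy]-4-[(2R,5R)-5-(2-hydroxypropan-2-yl)-2-methyloxolan-2-yl]oct-6-enal
Conditions: TEMPO (10 mol%), PhI(OAc)2, CH2Cl2, 23 °C
Reagents that add atoms: none
Why: Oxoammonium oxidation of the only primary alcohol should give the C10 aldehyde, with the tertiary alcohol and silyl ethers inert.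

Step 10
Reactants: 16 allyl acetoacetate
Product: 18 allyl diazoacetate, via allyl 2-diazoacetoacetate 17 (not isolated)
Conditions: p-acetamidobenzenesulfonyl azide, Et3N, MeCN, 0 → 23 °C; then aq. LiOH, 0 °C
Reagents that add atoms: p-acetamidobenzenesulfonyl azide CC(=O)Nc1ccc(cc1)S(=O)(=O)N=[N+]=[N-]
Why: Regitz diazo transfer to the active methylene followed by deacetylative cleavage should give the diazoacetate.

Step 11
Reactants: 15 aldehyde; 18 allyl diazoacetate
Product: 19 prop-2-en-1-yl (6R,7S,8E)-7,10-bis[(tert-butyldimethylsilyl)oxy]-6-[(2R,5R)-5-(2-hydroxypropan-2-yl)-2-methyloxolan-2-yl]-3-oxodec-8-enoate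
Conditions: 18 (1.3 equiv), SnCl2 (15 mol%), CH2Cl2, 23 °C
Reagents that add atoms: none
Why: The Roskamp reaction (Lewis-acid-promoted diazoacetate addition, 1,2-hydride shift, loss of N2) should convert the aldehyde into the β-keto ester without base, making the future C1 the only doubly activated carbon.

Step 12
Reactants: 19 β-keto ester; 20 tert-butyl(2-iodoethoxy)dimethylsilane
Product: 21 C1-alkylated β-keto ester (2-{2-[(tert-butyldimethylsilyl)oxy]ethyl} derivative of 19; both epimers at the new centre)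
Conditions: 20 (1.5 equiv), Cs2CO3 (1.5 equiv), DMF, 40 °C
Reagents that add atoms: none
Why: SN2 C-alkylation of the β-keto ester enolate with the primary iodide should install the C2–C3 arm on C1; the new centre is a mixture, which does not matter because it becomes quaternary in step 15.

Step 13
Reactants: 21 tris-silyl ether
Product: 22 prop-2-en-1-yl (6R,7S,8E)-7-[(tert-butyldimethylsilyl)oxy]-10-hydroxy-2-(2-hydroxyethyl)-6-[(2R,5R)-5-(2-hydroxypropan-2-yl)-2-methyloxolan-2-yl]-3-oxodec-8-enoate
Conditions: HF·pyridine, pyridine, THF, 0 °C; crude product taken on at once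
Reagents that add atoms: none
Why: Fluoride-mediated desilylation should remove the two primary silyl ethers much faster than the hindered secondary C6 silyl ether.

Step 14
Reactants: 22 diol
Product: 23 prop-2-en-1-yl (6R,7S,8E)-7-[(tert-butyldimethylsilyl)oxy]-6-[(2R,5R)-5-(2-hydroxypropan-2-yl)-2-methyloxolan-2-yl]-3,10-dioxo-2-(2-oxoethyl)dec-8-enoate
Conditions: SO3·pyridine, i-Pr2NEt, DMSO/CH2Cl2, 0 °C; used directly
Reagents that add atoms: none
Why: Parikh–Doering oxidation should convert both primary alcohols (allylic C17 and C3) into aldehydes under non-acidic conditions that spare the β-keto ester.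

Step 15
Reactants: 23 open-chain keto ester dialdehyde
Product: 26 cis-fused bicyclic keto enal ester (C17 aldehyde on C4, C3=C4, C10 ketone, allyl ester on C1 cis to H-5, 6β-silyloxy, 7β side chain), via Michael adduct 24 (not isolated), via aldol adduct 25 (not isolated)
Conditions: (R)-α,α-diphenylprolinol trimethylsilyl ether (20 mol%), PhCO2H (20 mol%), toluene (0.005 M), 23 °C
Reagents that add atoms: none
Why: Proposed new method: the amine condenses with the conjugated C17 aldehyde to an (E)-iminium ion, the β-keto ester enol adds through C1 to C5 (7-exo-trig, closing the seven-membered ring), and the C4 enamine released by this addition attacks the C3 aldehyde (5-exo-trig enol-exo aldol, closing the five-membered ring) before loss of water and hydrolysis return the catalyst. The closest known reaction type is the amine-catalysed Michael/aldol-condensation [3+2] annulation of enals with 2-(2-oxoethyl)-1,3-dicarbonyl compounds, proposed here with both partners in one chain so that the first bond also closes a seven-membered ring. C5 is set by the catalyst: the diphenyl(silyloxy)methyl group of the (R)-amine shields the Si face of C5 in the s-trans iminium ion and C1 adds to the Re face, with the C6 silyloxy group anti to the forming bond. The quaternary C1 forms in a reversible Michael step and is funnelled to the epimer (ester cis to H-5) that can close the cis-fused cyclopentene; it is reset in step 16, and C3 and C4 end as sp2 carbons. Three selectivities are needed: C1 and not C9 as donor (only C1 is doubly activated), the enal and not the saturated aldehyde as acceptor (only the enal gives a conjugated iminium ion), and C4 and not C2 as aldol donor (the enamine is created at C4 by the conjugate addition itself). High dilution should suppress intermolecular Michael and aldol reactions.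

Step 16
Reactants: 26 bicyclic keto enal ester
Product: 28 cis-fused keto enal (H-1 cis to H-5), via β-keto acid 27 (not isolated)
Conditions: Pd(OAc)2 (5 mol%), PPh3 (20 mol%), HCO2H, Et3N, THF, 23 → 40 °C
Reagents that add atoms: none
Why: Zerovalent palladium formed in situ ionises the allyl ester (Tsuji–Trost-type deallylation with formate as hydride donor), the β-keto acid decarboxylates, and C1 is set by protonation and amine equilibration to the cis ring fusion.

Step 17
Reactants: 28 keto enal
Product: 29 keto allylic alcohol (C17 as CH2OH)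
Conditions: NaBH4, MeOH/CH2Cl2, −78 °C
Reagents that add atoms: none
Why: Borohydride 1,2-reduction of the conjugated aldehyde should be much faster than reduction of the hindered α-branched cycloheptanone at −78 °C.

Step 18
Reactants: 29 keto allylic alcohol
Product: 30 C10-methylene allylic alcohol
Conditions: Ph3PCH3Br (5 equiv), KOtBu (4.8 equiv), THF, 0 → 40 °C
Reagents that add atoms: methyltriphenylphosphonium bromide C[P+](c1ccccc1)(c1ccccc1)c1ccccc1.[Br-]
Why: Wittig methylenation should convert the C10 ketone into the exocyclic alkene (the hydroxyls ride as alkoxides), and any base-induced equilibration at C1 returns the cis-fused ketone before olefination.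

Step 19
Reactants: 30 C10-methylene allylic alcohol
Product: 32 6-O-silyl deacetyl derivative of the target (C17 methyl, C15 OH free), via allylic mesylate 31 (not isolated)
Conditions: MsCl (1.2 equiv), Et3N, CH2Cl2, −40 °C; then LiBHEt3, THF, −40 → 0 °C
Reagents that add atoms: none
Why: Selective sulfonylation of the primary allylic alcohol followed by SN2 hydride displacement at the primary carbon should give the C17 methyl without allylic transposition.

Step 20
Reactants: 32 6-O-silyl deacetyl derivative of the target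
Product: 33 6-O-silyl derivative of the target
Conditions: Ac2O, DMAP, Et3N, CH2Cl2, 35 °C
Reagents that add atoms: acetic anhydride CC(=O)OC(C)=O
Why: DMAP-catalysed acylation should acetylate the only free hydroxyl, the tertiary C15 alcohol, while C6 is still silylated.

Step 21
Reactants: 33 6-O-silyl derivative of the target
Product: 34 target
Conditions: HF·pyridine, THF, 0 → 23 °C
Reagents that add atoms: none
Why: Fluoride-mediated desilylation should free the C6 hydroxyl and leave the tertiary acetate and both alkenes untouched.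

## Compound list

1 | nerol, (2Z)-3,7-dimethylocta-2,6-dien-1-ol | CC(C)=CCC/C(C)=C\CO | starting material
2 | (2S,3R)-2,3-epoxynerol, [(2S,3R)-3-methyl-3-(4-methylpent-3-en-1-yl)oxiran-2-yl]methanol | OC[C@@H]1O[C@]1(C)CCC=C(C)C | intermediate
3 | allylmagnesium bromide | C=CC[Mg]Br | starting material
4 | (2R,3R)-3,7-dimethyl-2-(prop-2-en-1-yl)oct-6-ene-1,3-diol | OC[C@@H](CC=C)[C@](C)(O)CCC=C(C)C | intermediate
5 | (2R,3R)-5-[(2S)-3,3-dimethyloxiran-2-yl]-3-methyl-2-(prop-2-en-1-yl)pentane-1,3-diol (not isolated) | OC[C@@H](CC=C)[C@](C)(O)CC[C@@H]1OC1(C)C | intermediate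
6 | 2-[(2R,5R)-5-[(2R)-1-hydroxypent-4-en-2-yl]-5-methyloxolan-2-yl]propan-2-ol | OC[C@@H](CC=C)[C@@]1(C)CC[C@H](C(C)(C)O)O1 | intermediate
7 | (2S)-2-[(2R,5R)-5-(2-hydroxypropan-2-yl)-2-methyloxolan-2-yl]pent-4-enal | O=C[C@@H](CC=C)[C@@]1(C)CC[C@H](C(C)(C)O)O1 | intermediate
8 | tert-butyldimethyl(prop-2-yn-1-yloxy)silane | C#CCO[Si](C)(C)C(C)(C)C | starting material
9 | lithium acetylide of 8 (not isolated) | [Li]C#CCO[Si](C)(C)C(C)(C)C | intermediate
10 | (4R,5R)-1-[(tert-butyldimethylsilyl)oxy]-5-[(2R,5R)-5-(2-hydroxypropan-2-yl)-2-methyloxolan-2-yl]oct-7-en-2-yn-4-ol | O[C@@H](C#CCO[Si](C)(C)C(C)(C)C)[C@@H](CC=C)[C@@]1(C)CC[C@H](C(C)(C)O)O1 | intermediate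
11 | (2E,4S,5R)-1-[(tert-butyldimethylsilyl)oxy]-5-[(2R,5R)-5-(2-hydroxypropan-2-yl)-2-methyloxolan-2-yl]octa-2,7-dien-4-ol | O[C@@H](/C=C/CO[Si](C)(C)C(C)(C)C)[C@@H](CC=C)[C@@]1(C)CC[C@H](C(C)(C)O)O1 | intermediate
12 | 2-[(2R,5R)-5-[(4R,5S,6E)-5,8-bis[(tert-butyldimethylsilyl)oxy]octa-1,6-dien-4-yl]-5-methyloxolan-2-yl]propan-2-ol | CC(C)(C)[Si](C)(C)O[C@@H](/C=C/CO[Si](C)(C)C(C)(C)C)[C@@H](CC=C)[C@@]1(C)CC[C@H](C(C)(C)O)O1 | intermediate
13 | B-alkyl-9-borabicyclo[3.3.1]nonane from 12, boron on the terminal carbon (not isolated) | CC(C)(C)[Si](C)(C)O[C@@H](/C=C/CO[Si](C)(C)C(C)(C)C)[C@@H](CCCB1C2CCCC1CCC2)[C@@]1(C)CC[C@H](C(C)(C)O)O1 | intermediate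
14 | (4R,5S,6E)-5,8-bis[(tert-butyldimethylsilyl)oxy]-4-[(2R,5R)-5-(2-hydroxypropan-2-yl)-2-methyloxolan-2-yl]oct-6-en-1-ol | CC(C)(C)[Si](C)(C)O[C@@H](/C=C/CO[Si](C)(C)C(C)(C)C)[C@@H](CCCO)[C@@]1(C)CC[C@H](C(C)(C)O)O1 | intermediate
15 | (4R,5S,6E)-5,8-bis[(tert-butyldimethylsilyl)oxy]-4-[(2R,5R)-5-(2-hydroxypropan-2-yl)-2-methyloxolan-2-yl]oct-6-enal | CC(C)(C)[Si](C)(C)O[C@@H](/C=C/CO[Si](C)(C)C(C)(C)C)[C@@H](CCC=O)[C@@]1(C)CC[C@H](C(C)(C)O)O1 | intermediate
16 | allyl acetoacetate, prop-2-en-1-yl 3-oxobutanoate | CC(=O)CC(=O)OCC=C | starting material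
17 | allyl 2-diazo-3-oxobutanoate (not isolated) | CC(=O)C(=[N+]=[N-])C(=O)OCC=C | intermediate
18 | allyl diazoacetate | [N-]=[N+]=CC(=O)OCC=C | intermediate
19 | prop-2-en-1-yl (6R,7S,8E)-7,10-bis[(tert-butyldimethylsilyl)oxy]-6-[(2R,5R)-5-(2-hydroxypropan-2-yl)-2-methyloxolan-2-yl]-3-oxodec-8-enoate | CC(C)(C)[Si](C)(C)O[C@@H](/C=C/CO[Si](C)(C)C(C)(C)C)[C@@H](CCC(=O)CC(=O)OCC=C)[C@@]1(C)CC[C@H](C(C)(C)O)O1 | intermediate
20 | tert-butyl(2-iodoethoxy)dimethylsilane | ICCO[Si](C)(C)C(C)(C)C | starting material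
21 | 2-{2-[(tert-butyldimethylsilyl)oxy]ethyl} derivative of 19 (both C2 epimers) | CC(C)(C)[Si](C)(C)O[C@@H](/C=C/CO[Si](C)(C)C(C)(C)C)[C@@H](CCC(=O)C(CCO[Si](C)(C)C(C)(C)C)C(=O)OCC=C)[C@@]1(C)CC[C@H](C(C)(C)O)O1 | intermediate
22 | prop-2-en-1-yl (6R,7S,8E)-7-[(tert-butyldimethylsilyl)oxy]-10-hydroxy-2-(2-hydroxyethyl)-6-[(2R,5R)-5-(2-hydroxypropan-2-yl)-2-methyloxolan-2-yl]-3-oxodec-8-enoate | CC(C)(C)[Si](C)(C)O[C@@H](/C=C/CO)[C@@H](CCC(=O)C(CCO)C(=O)OCC=C)[C@@]1(C)CC[C@H](C(C)(C)O)O1 | intermediate
23 | prop-2-en-1-yl (6R,7S,8E)-7-[(tert-butyldimethylsilyl)oxy]-6-[(2R,5R)-5-(2-hydroxypropan-2-yl)-2-methyloxolan-2-yl]-3,10-dioxo-2-(2-oxoethyl)dec-8-enoate | CC(C)(C)[Si](C)(C)O[C@@H](/C=C/C=O)[C@@H](CCC(=O)C(CC=O)C(=O)OCC=C)[C@@]1(C)CC[C@H](C(C)(C)O)O1 | intermediate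
24 | Michael adduct, drawn as the free dialdehyde: cycloheptanone with CH2CHO on C5 and on C1, allyl ester on C1 (not isolated) | O=C1CC[C@@H]([C@@]2(C)CC[C@H](C(C)(C)O)O2)[C@@H](O[Si](C)(C)C(C)(C)C)[C@@H](CC=O)[C@]1(CC=O)C(=O)OCC=C | intermediate
25 | aldol adduct: bicyclic β-hydroxy aldehyde, OH on C3, CHO on C4, epimers at C3 and C4 (not isolated) | O=C1CC[C@@H]([C@@]2(C)CC[C@H](C(C)(C)O)O2)[C@@H](O[Si](C)(C)C(C)(C)C)[C@H]2C(C=O)C(O)C[C@@]12C(=O)OCC=C | intermediate
26 | bicyclic keto enal ester: C3=C4, C17 CHO, C10 ketone, 1α-allyl ester, H-5α, 6β-OTBS, 7β side chain | O=C1CC[C@@H]([C@@]2(C)CC[C@H](C(C)(C)O)O2)[C@@H](O[Si](C)(C)C(C)(C)C)[C@H]2C(C=O)=CC[C@@]12C(=O)OCC=C | intermediate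
27 | β-keto acid from 26 (not isolated) | O=C1CC[C@@H]([C@@]2(C)CC[C@H](C(C)(C)O)O2)[C@@H](O[Si](C)(C)C(C)(C)C)[C@H]2C(C=O)=CC[C@@]12C(=O)O | intermediate
28 | cis-fused keto enal: H-1α, H-5α, C17 CHO, C10 ketone, 6β-OTBS | O=C1CC[C@@H]([C@@]2(C)CC[C@H](C(C)(C)O)O2)[C@@H](O[Si](C)(C)C(C)(C)C)[C@H]2C(C=O)=CC[C@@H]12 | intermediate
29 | keto allylic alcohol: C17 CH2OH, C10 ketone | O=C1CC[C@@H]([C@@]2(C)CC[C@H](C(C)(C)O)O2)[C@@H](O[Si](C)(C)C(C)(C)C)[C@H]2C(CO)=CC[C@@H]12 | intermediate
30 | C10-methylene allylic alcohol: C17 CH2OH | C=C1CC[C@@H]([C@@]2(C)CC[C@H](C(C)(C)O)O2)[C@@H](O[Si](C)(C)C(C)(C)C)[C@H]2C(CO)=CC[C@@H]12 | intermediate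
31 | C17 allylic mesylate (not isolated) | C=C1CC[C@@H]([C@@]2(C)CC[C@H](C(C)(C)O)O2)[C@@H](O[Si](C)(C)C(C)(C)C)[C@H]2C(COS(C)(=O)=O)=CC[C@@H]12 | intermediate
32 | 6-O-(tert-butyldimethylsilyl) deacetyl derivative of the target | C=C1CC[C@@H]([C@@]2(C)CC[C@H](C(C)(C)O)O2)[C@@H](O[Si](C)(C)C(C)(C)C)[C@H]2C(C)=CC[C@@H]12 | intermediate
33 | 6-O-(tert-butyldimethylsilyl) derivative of the target | C=C1CC[C@@H]([C@@]2(C)CC[C@H](C(C)(C)OC(C)=O)O2)[C@@H](O[Si](C)(C)C(C)(C)C)[C@H]2C(C)=CC[C@@H]12 | intermediate
34 | target | C=C1CC[C@@H]([C@@]2(C)CC[C@H](C(C)(C)OC(C)=O)O2)[C@@H](O)[C@H]2C(C)=CC[C@@H]12 | target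

## Step count and risks

Total steps: 21. Longest linear sequence: 20 steps (steps 1–9 and 11–21, from nerol); step 10 is a one-step side branch.

Steps most likely to fail:

1. Step 15 (proposed new method). The seven-membered Michael closure may be too slow, so that the 1,4-keto aldehyde drains by intramolecular aldol condensation to a cyclopentenone or by cyclodehydration to a furan; regiocontrol in the aldol closure or facial control at C5 may also erode. The fallback separates the two bond formations and never generates the 1,4-keto aldehyde. It sets out from 19: C-allylation (allyl bromide, K2CO3, acetone) should give the C1-allyl β-keto ester F1; HF·pyridine should remove only the primary allylic silyl ether to give the allylic alcohol F2; MnO2 should give the enal F3; a Cs2CO3-mediated intramolecular Michael addition in dilute MeCN (facial selectivity at C5 then rests on the substrate and may need epimer separation) should give the cycloheptanone aldehyde F4; Mannich α-methylenation with Eschenmoser's salt and Et3N should give the α-methylene aldehyde F5; ring-closing metathesis with the second-generation Grubbs catalyst, RuCl2(=CHPh)(H2IMes)(PCy3), between the 2-formylvinyl group and the C-allyl group then closes the cyclopentene, and the route is rejoined at 26.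

2. Step 16. Protonation of the enol at C1 may occur from the wrong face, or equilibration may not favour the cis ring fusion. The fallback replaces thermodynamic control by catalyst control: starting again from 26, a ligand-controlled decarboxylative protonation (Pd(OAc)2, a tert-butyl-PHOX ligand, Meldrum's acid as proton donor, both ligand enantiomers screened for α-face delivery) would give 28 under kinetic control; no new compound is involved.

3. Step 5. Facial selectivity in the acetylide addition may be poor, because chelation by the oxolane oxygen and 1,3-induction oppose the Felkin–Anh sense. The fallback moves the stereocentre to reagent control: the mixture of C6 epimers of 10 would be oxidised (MnO2) to the ynone F6 and reduced with (R)-2-methyl-CBS-oxazaborolidine and catecholborane (alkynyl as the small group), returning to 10 as the single (4R) epimer.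

Further compounds
F1 | step 15 | C1-allyl β-keto ester (2-allyl derivative of 19) | CC(C)(C)[Si](C)(C)O[C@@H](/C=C/CO[Si](C)(C)C(C)(C)C)[C@@H](CCC(=O)C(CC=C)C(=O)OCC=C)[C@@]1(C)CC[C@H](C(C)(C)O)O1
F2 | step 15 | allylic alcohol from F1 (C17 OH free) | CC(C)(C)[Si](C)(C)O[C@@H](/C=C/CO)[C@@H](CCC(=O)C(CC=C)C(=O)OCC=C)[C@@]1(C)CC[C@H](C(C)(C)O)O1
F3 | step 15 | enal from F2 | CC(C)(C)[Si](C)(C)O[C@@H](/C=C/C=O)[C@@H](CCC(=O)C(CC=C)C(=O)OCC=C)[C@@]1(C)CC[C@H](C(C)(C)O)O1
F4 | step 15 | cycloheptanone aldehyde (CH2CHO on C5, allyl and allyl ester on C1) | O=C1CC[C@@H]([C@@]2(C)CC[C@H](C(C)(C)O)O2)[C@@H](O[Si](C)(C)C(C)(C)C)[C@@H](CC=O)[C@]1(CC=C)C(=O)OCC=C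
F5 | step 15 | α-methylene aldehyde from F4 | O=C1CC[C@@H]([C@@]2(C)CC[C@H](C(C)(C)O)O2)[C@@H](O[Si](C)(C)C(C)(C)C)[C@@H](C(=C)C=O)[C@]1(CC=C)C(=O)OCC=C
F0 | step 16 | none | none
F6 | step 5 | ynone from the C6 epimers of 10 | O=C(C#CCO[Si](C)(C)C(C)(C)C)[C@@H](CC=C)[C@@]1(C)CC[C@H](C(C)(C)O)O1
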